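Remark on the chemistry: commercial (+)-limonene 1,2-oxide (the cis/trans epoxide mixture made from (R)-limonene) is taken as the chiral-pool starting material, and diene 12 is drawn as its (1E,3Z) isomer although its alkene geometry is immaterial because both double bonds end up in the arene.

## Structural features

The target is a flavone: a 4H-chromen-4-one in which benzo ring A is fused to pyranone ring C through C4a–C8a, with a 4-hydroxyphenyl ring B at C2. Ring A is fully differentiated: hydroxyls at C5 (hydrogen-bonded to the C4 carbonyl) and C7, hydrogen at C6, and at C8, next to the fusion carbon C8a, a ten-carbon 5-methyl-2-(prop-1-en-2-yl)hex-5-enyl chain. The only stereocentre is C2'' of that chain (R); it has no stereogenic neighbour, is allylic to the isopropenyl group and sits one methylene away from the arene. Fragile features are the two 1,1-disubstituted alkenes (protonation, cation–olefin cyclisation, migration, hydrogenation, electrophilic halogen), the three phenols, and the stereocentre itself, which would racemise through any carbonyl, cation or radical on an adjacent carbon. The real difficulty is regiochemical and stereochemical at once: the chain must go to C8 and not to C6 (direct alkylation of a 5,7-dihydroxyflavone or a phloroglucinol does not discriminate, and acid interconverts the isomers by the Wessely–Moser rearrangement), and the stereocentre lies where there is no functional handle. The key step exploits that C5(O)–C6–C7(O)–C8(alkyl) is the chain of a gamma-alkylated beta-keto ester at the dienolate level, while C4a=C8a is the C5=C6 alkene of a 2-aryl-4-pyranone that already contains rings B and C; a bromine on the future C4a supplies the oxidation level for aromatisation.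

## Logic of the disconnections

24 ⇒ 23. No skeletal bond is cut, only O4'–Si. The ring B phenol must be masked while ring A is made, because a free phenol would protonate the ketene acetal end of 12 and consume the silyl triflate. A bulky silyl ether comes off without acid, hydrogen or oxidant, all of which the two alkenes forbid. There is no gain in skeleton. The forward step must cleave one aryl silyl ether beside a chromone and two alkenes, which fluoride at 0 °C should do.

23 ⇒ 12 + 19. The bonds C8–C8a and C4a–C5 are cut, that is, all of ring A except C4a–C8a. The 5,7-dioxygenation with the alkyl group at C8 is the retron of a 4-alkyl-1,3-dioxygenated diene, and C4a=C8a is an alkene that 19 already holds. The gain is two fragments of similar size, ring A with its whole substitution pattern in one operation, and no C6/C8 question because ring C exists before ring A. The stereocentre of 12 is two atoms from the reacting terminus. The forward step must bond the alkyl-bearing diene terminus to C6 of 19 and the acetal carbon to C5, then expel HBr and methanol without acid damage to the alkenes. Compounds 12 and 23 carry the same (R) centre and a consistent numbering and are used unchanged.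

12 ⇒ 11 ⇒ 10. The two O–Si bonds are cut. The diene is the bis-silylated dienolate of a beta-keto ester, so the skeleton is already complete in 10. The gain is a stable, purifiable precursor. The forward steps demand O-silylation of the enol, then kinetic gamma-deprotonation and O-silylation with exclusion of moisture.

10 ⇒ 8 (through 9). The C2–C3 bond of 10 (acyl carbon to methylene) is cut. The other obvious cut, at C4–C5, would require alkylating a keto ester dianion with a primary iodide branched at the beta carbon. Its beta hydrogen is allylic, so elimination to a diene would compete. That iodide could also be reached from the chiral pool only by excising a ring carbon through intermediates with the stereocentre alpha to a carbonyl group. Acylation keeps the stereocentre gamma to the nearest carbonyl throughout. The gain is an acid whose only functionality is remote from the stereocentre. The forward step demands a C-acylation under near-neutral conditions.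

8 ⇒ 6 ⇒ 4. Only C1 changes: the carboxyl carbon of 8 is the carbinol carbon of 6 and the terminal vinyl carbon of 4 (C–O bonds removed, C1=C2 restored). This is cut because a monosubstituted alkene can be told apart from 1,1-disubstituted ones by a hindered borane. The gain is a hydrocarbon with no protecting groups. The forward steps demand site-selective anti-Markovnikov hydroboration and an alcohol-to-acid oxidation that spares alkenes.

4 ⇒ 3. Both C=CH2 bonds are cut. The ketone of 3 becomes the 2-methylallyl terminus of the chain, and the aldehyde carbon, after methylenation, becomes the future C8 of ring A with its new methylene as the future C7. One operation serves both ends. The forward step demands excess ylide and no aldol cyclisation of the 1,6-dicarbonyl compound.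

3 ⇒ 1. C1 and C6 of 3 are reconnected into the cyclohexane ring. The p-menthane skeleton holds the stereocentre with its isopropenyl group and both arms in the right lengths and oxidation states, in high enantiomeric purity. The forward step must cleave the ring at the former trisubstituted alkene only, which the epoxide guarantees.

19 ⇒ 18 ⇒ 17. The C5–Br bond is cut and the C2=C3 unsaturation is returned to C2–H and C3–H2. In 17 there is a single enol-ether carbon, so bromination can only go to C5. Bromination of the fully unsaturated pyranone could choose C3, which is conjugated to the electron-rich aryl group. For the same reason the pyranone is not assembled by condensing an amide acetal with a 1,3-diketone, which would functionalise the central carbon and give a 3-acylpyranone. The forward steps demand electrophilic bromination of a vinylogous ester and a dehydrogenation that tolerates the vinyl bromide and the silyl ether.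

17 ⇒ 14 + 15. The bonds C2–C3 and O1–C6 are cut (hetero-Diels–Alder retron). The gain is a one-step ring C from an aldehyde and a commercial diene. The forward step needs a Lewis acid that an electron-rich aldehyde and an aryl silyl ether tolerate.

14 ⇒ 13. The O–Si bond is cut; this is a routine silylation.

## Other disconnections considered

Alternative 1: The cut is the C1''–C2'' bond, between the benzylic methylene and the stereocentre. Forward, the C8 trimethylammonium salt A2 of the intact flavone would be treated with base to release an ortho-quinone methide across C8 and O7. This would be trapped by the enamine formed from 5-methylhex-5-enal A3 and the (S)-diarylprolinol silyl ether A4, and hydrolysis would leave the pyrano-fused lactol A1.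
- In its favour: the flavone is bought, not built. C8 is addressed by an aminomethylation that prefers that position. The stereocentre is made catalytically and immediately parked in a lactol where it cannot epimerise. The step count is lower than in the chosen plan, so on step economy the alternative is the better.
- Against it here: A1 still lacks the isopropenyl group. Turning the lactol carbon into it needs methyl addition, oxidation and methylenation on a substrate with three free phenols, during which the stereocentre sits alpha to a ketone in the presence of a basic ylide. The quinone methide needs base while the enamine cycle needs a free secondary amine and usually an acid co-catalyst, so the two must be made to coexist. Enantiopurity would rest on catalyst control, not on a chiral-pool centre.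
- Comparison: on regiochemistry the plans are equal, since both address C8 only. On security of configuration the chosen plan is better, because its stereocentre is never placed next to a carbonyl group. On mechanism both key steps are extrapolations, the alternative arguably the smaller one.

Alternative 2: The cut removes C4 as a one-carbon unit and breaks C4a–C4, C4–C3 and O1–C2, leaving the ortho-iodophenol A6 and the arylacetylene A7. Forward, a carbonylative Sonogashira coupling under a divalent palladium phosphine catalyst with a secondary amine, followed by 6-endo closure of the ynone, would give the bis(silyl) ether A5.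
- In its favour: this ring C construction is an established flavone synthesis, so on precedent for the key step the alternative is better than the chosen plan. It is convergent and mild toward the alkenes.
- Against it here: the real difficulties move into A6, a hexasubstituted benzene with the chiral chain between two oxygens, iodine between two others, and the three oxygens told apart. Making it needs either a de novo ring A synthesis of the kind the chosen plan uses or a C-alkylation of a phloroglucinol with the C6/C8 ambiguity. The phenol that must cyclise is flanked by the bulky chain, and 5-exo closure to an aurone competes.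
- Comparison: regiocontrol is by protecting groups instead of by connectivity, so the chosen plan is better there. Compatibility of the catalytic step with the three alkenes is equal. The overall count would most likely be higher.

Alternative 3: The cut is C5–C6 of ring A; ring C is kept as a pyranone that masks a polyketide chain, precursor A9. Forward, two equivalents of a strong amide base would form the dianion of A9, and the acetyl methyl carbon would attack the ester on the pyranone (Dieckmann-type Claisen condensation). Enolisation would aromatise ring A to the allyl ether A8, which a zerovalent palladium catalyst would deallylate.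
- In its favour: like the chosen plan it fixes the 8-alkyl regiochemistry by having ring C in place first, so the two are equal there. It forms a single C–C bond and needs neither halogen nor Lewis acid near the acid-sensitive alkenes, so it is better on functional-group tolerance.
- Against it here: the side-chain carbon of A9 that is alpha to both the ring and the ketone is the most acidic position, so the required methyl enolate is the less favoured second anion. The ester is a vinylogous carbonate and a poor acceptor. Assembling A9 means joining the chiral chain to a carbon flanked by the pyranone and the ketone, which brings back alkylation with a beta-branched, elimination-prone electrophile or a long acylation sequence.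
- Comparison: equal on regiocontrol and on configuration (the stereocentre is a spectator in both). It is less convergent and probably longer. The final deprotection is equal in cost.

Key step: step 12

## Route

Step 1
Reactants: 1 (4R)-limonene 1,2-oxide [(4R)-1-methyl-4-(prop-1-en-2-yl)-7-oxabicyclo[4.1.0]heptane, cis/trans mixture]
Product: 3 (3R)-6-oxo-3-(prop-1-en-2-yl)heptanal, via (4R)-p-menth-8-ene-1,2-diol 2 (not isolated)
Conditions: H5IO6 (1.1 equiv), THF–H2O, 0 °C to rt
Reagents that add atoms: water, O
Why: Acid-promoted epoxide hydrolysis followed by periodate glycol cleavage (Malaprade reaction) opens the ring between the two epoxide carbons; both epoxide stereocentres vanish, so the cis/trans mixture converges, and C4 (beta to the aldehyde, gamma to the ketone) is not enolisable.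

Step 2
Reactants: 3 (3R)-6-oxo-3-(prop-1-en-2-yl)heptanal
Product: 4 (5R)-2-methyl-5-(prop-1-en-2-yl)octa-1,7-diene
Conditions: Ph3PCH3Br (3.0 equiv), KOtBu (2.9 equiv), THF, 0 °C; add 3 at −78 °C, then rt
Reagents that add atoms: methyltriphenylphosphonium bromide, C[P+](c1ccccc1)(c1ccccc1)c1ccccc1.[Br-]
Why: Double Wittig methylenation turns the aldehyde into a vinyl group and the ketone into the 2-methylallyl terminus; adding the dicarbonyl compound to excess preformed ylide at low temperature lets olefination outrun aldol cyclisation, and the stereocentre has no acidic hydrogen.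

Step 3
Reactants: 4 (5R)-2-methyl-5-(prop-1-en-2-yl)octa-1,7-diene
Product: 6 (4R)-7-methyl-4-(prop-1-en-2-yl)oct-7-en-1-ol, via alkyl(disiamyl)borane 5 (not isolated)
Conditions: (Sia)2BH [bis(3-methylbutan-2-yl)borane, 1.05 equiv, from BH3·SMe2 and 2-methylbut-2-ene], THF, 0 °C; then NaOH, H2O2, 0 °C to rt
Reagents that add atoms: hydrogen peroxide, OO
Why: Hydroboration–oxidation: the hindered dialkylborane should add to the single monosubstituted alkene much faster than to the two 1,1-disubstituted alkenes and place boron on the terminal carbon; oxidation with retention gives the primary alcohol (the descriptor of 5 is S by priority rules only, the centre is untouched).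

Step 4
Reactants: 6 (4R)-7-methyl-4-(prop-1-en-2-yl)oct-7-en-1-ol
Product: 8 (4R)-7-methyl-4-(prop-1-en-2-yl)oct-7-enoic acid, via (4R)-7-methyl-4-(prop-1-en-2-yl)oct-7-enal 7 (not isolated)
Conditions: TEMPO (0.2 equiv), PhI(OAc)2 (2.2 equiv), MeCN–H2O (1:1), rt
Reagents that add atoms: water, O
Why: Oxoammonium (TEMPO) oxidation takes the primary alcohol through aldehyde 7 and its hydrate to the acid under near-neutral conditions that do not touch isolated alkenes; the stereocentre is gamma to the new carbonyl.

Step 5
Reactants: 8 (4R)-7-methyl-4-(prop-1-en-2-yl)oct-7-enoic acid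
Product: 10 methyl (6R)-9-methyl-3-oxo-6-(prop-1-en-2-yl)dec-9-enoate, via acyl imidazolide 9 (not isolated)
Conditions: CDI (1.2 equiv), THF, rt; then KO2CCH2CO2Me (1.5 equiv), MgCl2 (1.5 equiv), Et3N (1.5 equiv), THF–MeCN, rt to 40 °C; cold dilute HCl work-up
Reagents that add atoms: potassium methyl malonate, COC(=O)CC(=O)[O-].[K+]
Why: Masamune–Brooks homologation: imidazolide 9 C-acylates the magnesium enolate of the malonate half-ester and the adduct decarboxylates on acidic work-up, giving the beta-keto ester without strong base and without any leaving group near the stereocentre.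

Step 6
Reactants: 10 methyl (6R)-9-methyl-3-oxo-6-(prop-1-en-2-yl)dec-9-enoate
Product: 11 methyl (2Z,6R)-9-methyl-6-(prop-1-en-2-yl)-3-(trimethylsilyloxy)deca-2,9-dienoate
Conditions: Me3SiCl (1.5 equiv), Et3N (1.6 equiv), toluene, rt, 48 h; filtration under argon
Reagents that add atoms: chlorotrimethylsilane, C[Si](C)(C)Cl
Why: Soft enolisation and O-silylation of the beta-keto ester give the 3-silyloxy enoate; the C2=C3 geometry (Z drawn, a mixture is acceptable) is lost in the next step.

Step 7
Reactants: 11 methyl (2Z,6R)-9-methyl-6-(prop-1-en-2-yl)-3-(trimethylsilyloxy)deca-2,9-dienoate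
Product: 12 (1E,3Z,6R)-1-methoxy-9-methyl-6-(prop-1-en-2-yl)-1,3-bis(trimethylsilyloxy)deca-1,3,9-triene
Conditions: LiN(i-Pr)2 (1.3 equiv, from i-Pr2NH and n-BuLi), THF, −78 °C; Me3SiCl (1.4 equiv), −78 °C to rt; hexane, filtration under argon, used crude
Reagents that add atoms: chlorotrimethylsilane, C[Si](C)(C)Cl
Why: Kinetic gamma-deprotonation of the vinylogous ester and O-silylation of the dienolate give the 1-methoxy-1,3-bis(silyloxy)diene; the stereocentre is beta to the deprotonated carbon and carries no acidic hydrogen.

Step 8
Reactants: 13 4-hydroxybenzaldehyde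
Product: 14 4-(triisopropylsilyloxy)benzaldehyde
Conditions: i-Pr3SiCl (1.1 equiv), imidazole (2.2 equiv), DMF, rt
Reagents that add atoms: chlorotriisopropylsilane, CC(C)[Si](Cl)(C(C)C)C(C)C
Why: Standard imidazole-promoted silylation of a phenol; the bulky aryl silyl ether is chosen to survive Lewis acid, bromination, DDQ and catalytic silyl triflate.

Step 9
Reactants: 14 4-(triisopropylsilyloxy)benzaldehyde; 15 (E)-1-methoxy-3-(trimethylsilyloxy)buta-1,3-diene
Product: 17 rac-2-[4-(triisopropylsilyloxy)phenyl]-2,3-dihydro-4H-pyran-4-one, via 5,6-dihydro-2H-pyran cycloadduct 16 (not isolated)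
Conditions: ZnCl2 (0.5 equiv), THF, rt; then TFA (cat.), CH2Cl2, 0 °C
Reagents that add atoms: none
Why: Lewis acid-catalysed hetero-Diels–Alder reaction of the aldehyde with the 1-alkoxy-3-silyloxydiene, then acid-induced loss of MeOSiMe3 from 16 to the vinylogous ester; the C2 stereocentre is racemic and is destroyed in step 11.

Step 10
Reactants: 17 rac-2-[4-(triisopropylsilyloxy)phenyl]-2,3-dihydro-4H-pyran-4-one
Product: 18 rac-5-bromo-2-[4-(triisopropylsilyloxy)phenyl]-2,3-dihydro-4H-pyran-4-one
Conditions: NBS (1.05 equiv), CH2Cl2, 0 °C to rt, dark
Reagents that add atoms: N-bromosuccinimide, O=C1CCC(=O)N1Br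
Why: Electrophilic alpha-bromination of a vinylogous ester: C5 is the only enol-ether carbon, so the position of bromine is unambiguous, and it is far more nucleophilic than the silyloxy arene.

Step 11
Reactants: 18 rac-5-bromo-2-[4-(triisopropylsilyloxy)phenyl]-2,3-dihydro-4H-pyran-4-one
Product: 19 5-bromo-2-[4-(triisopropylsilyloxy)phenyl]-4H-pyran-4-one
Conditions: DDQ (1.5 equiv), 1,4-dioxane, 90 °C
Reagents that add atoms: none
Why: Quinone dehydrogenation of the kind used for flavanone to flavone: DDQ removes hydride from C2, which is benzylic to an electron-rich arene and alpha to the ring oxygen, and loss of the C3 proton gives the pyranone; neither the vinyl bromide nor the silyl ether is affected.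

Step 12
Reactants: 12 (1E,3Z,6R)-1-methoxy-9-methyl-6-(prop-1-en-2-yl)-1,3-bis(trimethylsilyloxy)deca-1,3,9-triene (1.5 equiv); 19 5-bromo-2-[4-(triisopropylsilyloxy)phenyl]-4H-pyran-4-one
Product: 23 5,7-dihydroxy-8-[(2R)-5-methyl-2-(prop-1-en-2-yl)hex-5-en-1-yl]-2-[4-(triisopropylsilyloxy)phenyl]-4H-chromen-4-one, via 4-silyloxypyrylium triflate 20 (not isolated), via bromo cycloadduct 21 (not isolated), via 5,7-bis(trimethylsilyl) ether 22 (not isolated)
Conditions: Me3SiOTf (0.2 equiv), 2,6-di-tert-butylpyridine (0.3 equiv), CH2Cl2, −78 to 0 °C; DBU (2.0 equiv), 0 °C to rt; then citric acid, THF–H2O, rt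
Reagents that add atoms: none
Why: Proposed new method: Me3SiOTf silylates the carbonyl oxygen of 19 to give pyrylium 20, whose unsubstituted C6 (the other alpha position carries the electron-rich aryl group) is attacked by the nucleophilic C4 terminus of 12 in a vinylogous Mukaiyama–Michael addition that forms C8–C8a; the resulting 4-silyloxy-2H-pyran is a bromo-substituted silyl enol ether whose C5 then attacks the silylated ester (dioxocarbenium) carbon, forming C4a–C5 by a 6-(enolexo)-exo-trig closure of ring A and releasing Me3SiOTf, so that the two events amount to a formal Diels–Alder addition across C5=C6 and give 21. DBU then removes HBr across C4a–C8a (dehydrobromination of an alpha-bromo ketone) and methanol across C5/C8, which aromatises ring A to 22, and citric acid hydrolyses the two aryl trimethylsilyl ethers while the triisopropylsilyl ether stays. The closest known reaction types are the regiospecific cycloaddition–aromatisation of 1-alkoxy-1,3-bis(silyloxy)dienes with bromoquinones and the silyl triflate-promoted additions of silyl ketene acetals and bis(silyloxy)dienes to C2 of chromones; neither has been shown on a halogenated 4-pyranone. No stereocentre created here survives: C8, C8a, C4a and C5 of 21 are erased on aromatisation, and C2'' is a spectator two atoms from the reacting carbon with no acidic hydrogen. The step needs regiocontrol (alkyl next to C8a, not C4a), and polarity secures it: only C6 of 20 is an open electrophilic alpha position and only C5 carries the enol carbon and the leaving group, while the pre-formed ring C excludes a 6-alkyl isomer. It also needs the acid-labile 1,1-disubstituted alkenes to survive, which is why the triflate is catalytic and buffered by a hindered pyridine.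

Step 13
Reactants: 23 5,7-dihydroxy-8-[(2R)-5-methyl-2-(prop-1-en-2-yl)hex-5-en-1-yl]-2-[4-(triisopropylsilyloxy)phenyl]-4H-chromen-4-one
Product: 24 5,7-dihydroxy-2-(4-hydroxyphenyl)-8-[(2R)-5-methyl-2-(prop-1-en-2-yl)hex-5-en-1-yl]-4H-chromen-4-one
Conditions: Bu4NF (1.2 equiv), THF, 0 °C; aq. NH4Cl
Reagents that add atoms: none
Why: Fluoride cleavage of an aryl silyl ether, fast at 0 °C because the leaving group is a phenoxide conjugated to the chromone; alkenes, phenols and the stereocentre are inert.

## Compound list

1 | (4R)-limonene 1,2-oxide, (4R)-1-methyl-4-(prop-1-en-2-yl)-7-oxabicyclo[4.1.0]heptane, cis/trans mixture | C=C(C)[C@@H]1CCC2(C)OC2C1 | starting material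
2 | (4R)-1-methyl-4-(prop-1-en-2-yl)cyclohexane-1,2-diol, diastereomer mixture | C=C(C)[C@@H]1CCC(C)(O)C(O)C1 | intermediate (not isolated)
3 | (3R)-6-oxo-3-(prop-1-en-2-yl)heptanal | CC(=O)CC[C@H](CC=O)C(C)=C | intermediate
4 | (5R)-2-methyl-5-(prop-1-en-2-yl)octa-1,7-diene | C=C(C)CC[C@H](CC=C)C(=C)C | intermediate
5 | [(4S)-7-methyl-4-(prop-1-en-2-yl)oct-7-en-1-yl]bis(3-methylbutan-2-yl)borane (same spatial arrangement; S by priority) | C=C(C)CC[C@H](CCCB(C(C)C(C)C)C(C)C(C)C)C(=C)C | intermediate (not isolated)
6 | (4R)-7-methyl-4-(prop-1-en-2-yl)oct-7-en-1-ol | C=C(C)CC[C@H](CCCO)C(=C)C | intermediate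
7 | (4R)-7-methyl-4-(prop-1-en-2-yl)oct-7-enal | C=C(C)CC[C@H](CCC=O)C(=C)C | intermediate (not isolated)
8 | (4R)-7-methyl-4-(prop-1-en-2-yl)oct-7-enoic acid | C=C(C)CC[C@H](CCC(=O)O)C(=C)C | intermediate
9 | 1-[(4R)-7-methyl-4-(prop-1-en-2-yl)oct-7-enoyl]-1H-imidazole | C=C(C)CC[C@H](CCC(=O)n1ccnc1)C(=C)C | intermediate (not isolated)
10 | methyl (6R)-9-methyl-3-oxo-6-(prop-1-en-2-yl)dec-9-enoate | C=C(C)CC[C@H](CCC(=O)CC(=O)OC)C(=C)C | intermediate
11 | methyl (2Z,6R)-9-methyl-6-(prop-1-en-2-yl)-3-(trimethylsilyloxy)deca-2,9-dienoate | C=C(C)CC[C@H](CC/C(O[Si](C)(C)C)=C/C(=O)OC)C(=C)C | intermediate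
12 | (1E,3Z,6R)-1-methoxy-9-methyl-6-(prop-1-en-2-yl)-1,3-bis(trimethylsilyloxy)deca-1,3,9-triene | C=C(C)CC[C@H](C/C=C(O[Si](C)(C)C)/C=C(\OC)O[Si](C)(C)C)C(=C)C | intermediate (key-step precursor)
13 | 4-hydroxybenzaldehyde | O=Cc1ccc(O)cc1 | starting material
14 | 4-(triisopropylsilyloxy)benzaldehyde | O=Cc1ccc(O[Si](C(C)C)(C(C)C)C(C)C)cc1 | intermediate
15 | (E)-1-methoxy-3-(trimethylsilyloxy)buta-1,3-diene | CO/C=C/C(=C)O[Si](C)(C)C | starting material
16 | rac-2-methoxy-6-[4-(triisopropylsilyloxy)phenyl]-4-(trimethylsilyloxy)-5,6-dihydro-2H-pyran, cis/trans mixture | COC1C=C(O[Si](C)(C)C)CC(c2ccc(O[Si](C(C)C)(C(C)C)C(C)C)cc2)O1 | intermediate (not isolated)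
17 | rac-2-[4-(triisopropylsilyloxy)phenyl]-2,3-dihydro-4H-pyran-4-one | O=C1C=COC(c2ccc(O[Si](C(C)C)(C(C)C)C(C)C)cc2)C1 | intermediate
18 | rac-5-bromo-2-[4-(triisopropylsilyloxy)phenyl]-2,3-dihydro-4H-pyran-4-one | O=C1CC(c2ccc(O[Si](C(C)C)(C(C)C)C(C)C)cc2)OC=C1Br | intermediate
19 | 5-bromo-2-[4-(triisopropylsilyloxy)phenyl]-4H-pyran-4-one | O=c1cc(-c2ccc(O[Si](C(C)C)(C(C)C)C(C)C)cc2)occ1Br | intermediate (key-step precursor)
20 | 3-bromo-6-[4-(triisopropylsilyloxy)phenyl]-4-(trimethylsilyloxy)pyrylium trifluoromethanesulfonate | C[Si](C)(C)Oc1cc(-c2ccc(O[Si](C(C)C)(C(C)C)C(C)C)cc2)[o+]cc1Br.[O-]S(=O)(=O)C(F)(F)F | intermediate (not isolated)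
21 | 4a-bromo-5-methoxy-8-[(2R)-5-methyl-2-(prop-1-en-2-yl)hex-5-en-1-yl]-2-[4-(triisopropylsilyloxy)phenyl]-5,7-bis(trimethylsilyloxy)-4a,5,8,8a-tetrahydro-4H-chromen-4-one, diastereomer mixture at C4a, C5, C8, C8a | C=C(C)CC[C@H](CC1C(O[Si](C)(C)C)=CC(OC)(O[Si](C)(C)C)C2(Br)C(=O)C=C(c3ccc(O[Si](C(C)C)(C(C)C)C(C)C)cc3)OC12)C(=C)C | intermediate (not isolated)
22 | 8-[(2R)-5-methyl-2-(prop-1-en-2-yl)hex-5-en-1-yl]-2-[4-(triisopropylsilyloxy)phenyl]-5,7-bis(trimethylsilyloxy)-4H-chromen-4-one | C=C(C)CC[C@H](Cc1c(O[Si](C)(C)C)cc(O[Si](C)(C)C)c2c(=O)cc(-c3ccc(O[Si](C(C)C)(C(C)C)C(C)C)cc3)oc12)C(=C)C | intermediate (not isolated)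
23 | 5,7-dihydroxy-8-[(2R)-5-methyl-2-(prop-1-en-2-yl)hex-5-en-1-yl]-2-[4-(triisopropylsilyloxy)phenyl]-4H-chromen-4-one | C=C(C)CC[C@H](Cc1c(O)cc(O)c2c(=O)cc(-c3ccc(O[Si](C(C)C)(C(C)C)C(C)C)cc3)oc12)C(=C)C | intermediate (key-step product)
24 | 5,7-dihydroxy-2-(4-hydroxyphenyl)-8-[(2R)-5-methyl-2-(prop-1-en-2-yl)hex-5-en-1-yl]-4H-chromen-4-one | C=C(C)CC[C@H](Cc1c(O)cc(O)c2c(=O)cc(-c3ccc(O)cc3)oc12)C(=C)C | target

## Step count and least certain steps

Total: 13 steps (steps 1–7 for fragment 1, steps 8–11 for fragment 2, steps 12 and 13 after convergence). Longest linear sequence: 9 steps (steps 1–7, 12, 13).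

Step 12 (key step, proposed new method). What is most likely to go wrong is collapse of the cationic intermediate by desilylation before ring A closes, because triflate can remove the silyl group faster than the hindered bromo enol carbon attacks. The open-chain adduct is a beta-alkoxy ketone, and added base would then open ring C by retro-oxa-Michael reaction. Further risks are protonation of the 1,1-disubstituted alkenes by adventitious triflic acid and halophilic attack of the diene on bromine.

Fallback by known chemistry, setting out from 12 and returning at 24: ring A is made first by cycloaddition–aromatisation of the silyloxydiene with an acetylenic ketone, and ring C is closed last by C–O coupling. Diene 12 and 4-bromobut-3-yn-2-one F1 (from but-3-yn-2-one, NBS, catalytic AgNO3) would be combined in toluene, followed by an acidic aqueous work-up. Diels–Alder addition with the nucleophilic diene terminus on the bromine-bearing alkyne carbon, loss of methanol and desilylation should give 1-{2-bromo-4,6-dihydroxy-3-[(2R)-5-methyl-2-(prop-1-en-2-yl)hex-5-en-1-yl]phenyl}ethan-1-one F2, in which bromine marks the future C8a. Silylation (t-BuMe2SiCl, imidazole) would give the bis(silyl) ether F3. Its lithium enolate (LiN(SiMe3)2, THF, −78 °C) would add to aldehyde 14 to give the aldol F4, and Dess–Martin oxidation would give the 1,3-diketone F5. CuI, 1,10-phenanthroline and K3PO4 in DMF would close ring C by intramolecular Ullmann-type O-arylation of the diketone enolate, giving the tris(silyl) ether F6, and Bu4NF would remove all three silyl groups to deliver 24. Regiochemistry is again built in, since O1 can only enter where bromine stood, at the price of five more operations.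

Step 3. What is most likely to go wrong is insufficient site selectivity, that is, hydroboration of a 1,1-disubstituted alkene as well. The rate difference between alkene classes is finite and two such alkenes compete with one vinyl group.

Fallback, setting out from 3 and returning at 7: the carbonyl groups are told apart instead of the alkenes. Aldehyde-selective Wittig reaction of 3 with Ph3P=CHOMe (from Ph3PCH2OMe Cl and KN(SiMe3)2, 1.0 equiv, −78 °C) would give (5R)-8-methoxy-5-(prop-1-en-2-yl)oct-7-en-2-one F7. Methylenation of the ketone with Ph3P=CH2 would give (4R)-1-methoxy-7-methyl-4-(prop-1-en-2-yl)octa-1,7-diene F8. Brief hydrolysis of the enol ether (dilute HCl, THF, 0 °C) would give aldehyde 7, which the conditions of step 4, or NaClO2 (Pinnick oxidation), take on to 8.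

Step 11. What is most likely to go wrong is sluggish hydride abstraction, because the ring oxygen belongs to a vinylogous ester and stabilises the C2 cation less than an ether oxygen would. Forcing the temperature then invites decomposition of the electron-rich arene or loss of the silyl ether.

Fallback, setting out from 18 and returning at 19: the unsaturation is introduced through the enolate instead of by hydride abstraction. LiN(SiMe3)2 (THF, −78 °C) and PhSeCl would give rac-5-bromo-3-(phenylselanyl)-2-[4-(triisopropylsilyloxy)phenyl]-2,3-dihydro-4H-pyran-4-one F9. Oxidation with H2O2 (CH2Cl2, pyridine, 0 °C) would then trigger syn-elimination of the selenoxide across C2–C3 to give 19.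

## Further compounds

F1 | step 12 | 4-bromobut-3-yn-2-one | CC(=O)C#CBr
F2 | step 12 | 1-{2-bromo-4,6-dihydroxy-3-[(2R)-5-methyl-2-(prop-1-en-2-yl)hex-5-en-1-yl]phenyl}ethan-1-one | C=C(C)CC[C@H](Cc1c(O)cc(O)c(C(C)=O)c1Br)C(=C)C
F3 | step 12 | 1-{2-bromo-4,6-bis(tert-butyldimethylsilyloxy)-3-[(2R)-5-methyl-2-(prop-1-en-2-yl)hex-5-en-1-yl]phenyl}ethan-1-one | C=C(C)CC[C@H](Cc1c(O[Si](C)(C)C(C)(C)C)cc(O[Si](C)(C)C(C)(C)C)c(C(C)=O)c1Br)C(=C)C
F4 | step 12 | 1-{2-bromo-4,6-bis(tert-butyldimethylsilyloxy)-3-[(2R)-5-methyl-2-(prop-1-en-2-yl)hex-5-en-1-yl]phenyl}-3-hydroxy-3-[4-(triisopropylsilyloxy)phenyl]propan-1-one, mixture of carbinol epimers | C=C(C)CC[C@H](Cc1c(O[Si](C)(C)C(C)(C)C)cc(O[Si](C)(C)C(C)(C)C)c(C(=O)CC(O)c2ccc(O[Si](C(C)C)(C(C)C)C(C)C)cc2)c1Br)C(=C)C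
F5 | step 12 | 1-{2-bromo-4,6-bis(tert-butyldimethylsilyloxy)-3-[(2R)-5-methyl-2-(prop-1-en-2-yl)hex-5-en-1-yl]phenyl}-3-[4-(triisopropylsilyloxy)phenyl]propane-1,3-dione | C=C(C)CC[C@H](Cc1c(O[Si](C)(C)C(C)(C)C)cc(O[Si](C)(C)C(C)(C)C)c(C(=O)CC(=O)c2ccc(O[Si](C(C)C)(C(C)C)C(C)C)cc2)c1Br)C(=C)C
F6 | step 12 | 5,7-bis(tert-butyldimethylsilyloxy)-8-[(2R)-5-methyl-2-(prop-1-en-2-yl)hex-5-en-1-yl]-2-[4-(triisopropylsilyloxy)phenyl]-4H-chromen-4-one | C=C(C)CC[C@H](Cc1c(O[Si](C)(C)C(C)(C)C)cc(O[Si](C)(C)C(C)(C)C)c2c(=O)cc(-c3ccc(O[Si](C(C)C)(C(C)C)C(C)C)cc3)oc12)C(=C)C
F7 | step 3 | (5R)-8-methoxy-5-(prop-1-en-2-yl)oct-7-en-2-one, E/Z mixture | CC(=O)CC[C@H](CC=COC)C(C)=C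
F8 | step 3 | (4R)-1-methoxy-7-methyl-4-(prop-1-en-2-yl)octa-1,7-diene, E/Z mixture | C=C(C)CC[C@H](CC=COC)C(=C)C
F9 | step 11 | rac-5-bromo-3-(phenylselanyl)-2-[4-(triisopropylsilyloxy)phenyl]-2,3-dihydro-4H-pyran-4-one | O=C1C([Se]c2ccccc2)C(c2ccc(O[Si](C(C)C)(C(C)C)C(C)C)cc2)OC=C1Br
A1 | alternative 1 | pyrano-fused lactol of the flavone with the 3-methylbut-3-enyl branch at the new stereocentre, anomeric mixture | C=C(C)CC[C@@H]1Cc2c(cc(O)c3c(=O)cc(-c4ccc(O)cc4)oc23)OC1O
A2 | alternative 1 | [5,7-dihydroxy-2-(4-hydroxyphenyl)-4-oxo-4H-chromen-8-yl]-N,N,N-trimethylmethanaminium iodide | C[N+](C)(C)Cc1c(O)cc(O)c2c(=O)cc(-c3ccc(O)cc3)oc12.[I-]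
A3 | alternative 1 | 5-methylhex-5-enal | C=C(C)CCCC=O
A4 | alternative 1 | (S)-2-[diphenyl(trimethylsilyloxy)methyl]pyrrolidine | C[Si](C)(C)OC(c1ccccc1)(c1ccccc1)[C@@H]1CCCN1
A5 | alternative 2 | 5-(tert-butyldimethylsilyloxy)-2-[4-(tert-butyldimethylsilyloxy)phenyl]-7-hydroxy-8-[(2R)-5-methyl-2-(prop-1-en-2-yl)hex-5-en-1-yl]-4H-chromen-4-one | C=C(C)CC[C@H](Cc1c(O)cc(O[Si](C)(C)C(C)(C)C)c2c(=O)cc(-c3ccc(O[Si](C)(C)C(C)(C)C)cc3)oc12)C(=C)C
A6 | alternative 2 | 5-(tert-butyldimethylsilyloxy)-4-iodo-2-[(2R)-5-methyl-2-(prop-1-en-2-yl)hex-5-en-1-yl]benzene-1,3-diol | C=C(C)CC[C@H](Cc1c(O)cc(O[Si](C)(C)C(C)(C)C)c(I)c1O)C(=C)C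
A7 | alternative 2 | tert-butyl(4-ethynylphenoxy)dimethylsilane | C#Cc1ccc(O[Si](C)(C)C(C)(C)C)cc1
A8 | alternative 3 | 2-[4-(allyloxy)phenyl]-5,7-dihydroxy-8-[(2R)-5-methyl-2-(prop-1-en-2-yl)hex-5-en-1-yl]-4H-chromen-4-one | C=C(C)CC[C@H](Cc1c(O)cc(O)c2c(=O)cc(-c3ccc(OCC=C)cc3)oc12)C(=C)C
A9 | alternative 3 | methyl 6-[4-(allyloxy)phenyl]-2-[(5R)-8-methyl-2-oxo-5-(prop-1-en-2-yl)non-8-en-3-yl]-4-oxo-4H-pyran-3-carboxylate, epimer mixture at the side-chain carbon next to the ring | C=C(C)CC[C@H](CC(C(C)=O)c1oc(-c2ccc(OCC=C)cc2)cc(=O)c1C(=O)OC)C(=C)C
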